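# Total synthesis of (−)-macrocarpal D via (−)-α-gurjunene

## Retrosynthetic overview

1. Macrocarpal D ⇒ (−)-α-gurjunene + 2,4-diformylphloroglucinol + 3-methylbutanal. The C4–C9′ bond is made last by o-quinone-methide alkylation of the C4=C5 alkene; opening of the resulting cyclopropylcarbinyl cation gives the C5=C6 alkene and the C11 carbinol.
2. α-Gurjunene ⇒ bicyclic 4,6-diene (dimethylcyclopropanation) ⇒ hydroazulenone (Shapiro reaction).
3. Hydroazulenone ⇒ cis-3,4-disubstituted cycloheptanone (five-membered ring by aldol condensation; cis relation by hydrogenation).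
4. Cycloheptenone ⇒ cyclohexenone by one-carbon ring expansion (siloxycyclopropane, FeCl3) of the enolate from asymmetric conjugate methylation; side chain by Suzuki coupling.
5. Ring order: six → seven (ring expansion) → five → three; the arene is made separately from resorcinol.

Assumption: guaiane numbering (C1–C15) is used for the terpene carbons and C9′ for the benzylic carbon; in this numbering the target SMILES is 1R,4R,7R,10R,9′R.

## Route

**Step 1**
Reactants: 1 2-iodocyclohex-2-en-1-one; 2 2-ethenyl-2-methyl-1,3-dioxolane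
Product: 4 2-[2-(2-methyl-1,3-dioxolan-2-yl)ethyl]cyclohex-2-en-1-one, via alkylborane 3 (not isolated)
Conditions: 2, 9-BBN-H, THF, 0 °C → rt; then 1, PdCl2(dppf) (3 mol %), Ph3As, Cs2CO3, DMF–H2O, rt
Reagents that add atoms: none
Why: B-alkyl Suzuki–Miyaura coupling; anti-Markovnikov hydroboration gives a primary alkyl-9-BBN that couples with the α-iodoenone under mild conditions, and no stereocentre is formed.

**Step 2**
Reactants: 4 2-[2-(2-methyl-1,3-dioxolan-2-yl)ethyl]cyclohex-2-en-1-one
Product: 6 trimethyl{[(5R)-5-methyl-6-[2-(2-methyl-1,3-dioxolan-2-yl)ethyl]bicyclo[4.1.0]heptan-1-yl]oxy}silane (cis-fused; cyclopropane face not controlled), via silyl enol ether 5 (not isolated)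
Conditions: Me3Al, CuTC (5 mol %), chiral phosphoramidite L* (10 mol %; enantiomer giving 3R), Et2O, −30 °C; TMSOTf, −30 → 0 °C; then Et2Zn, CH2I2, 0 °C → rt
Reagents that add atoms: trimethylaluminium, C[Al](C)C; trimethylsilyl trifluoromethanesulfonate, C[Si](C)(C)OS(=O)(=O)C(F)(F)F; diiodomethane, ICI
Why: Tandem Cu-catalysed asymmetric conjugate addition–silylation–Simmons–Smith cyclopropanation; the ligand sets C10 (R), O-silylation fixes the enolate as the tetrasubstituted C6=C1 enol ether, and the two cyclopropane centres are destroyed in step 3.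

**Step 3**
Reactants: 6 siloxycyclopropane from step 2
Product: 9 (4R)-4-methyl-3-(3-oxobutyl)cyclohept-2-en-1-one, via chloro ketone 7 (not isolated), via ketal enone 8 (not isolated)
Conditions: FeCl3 (2.2 equiv), DMF, 0 °C → rt; NaOAc, MeOH, reflux; then 1 M HCl, THF, rt
Reagents that add atoms: water, O
Why: Ito–Saegusa ring expansion; one-electron oxidation by FeCl3 cleaves the internal cyclopropane bond to the ring-enlarged β-keto radical (a radical fragmentation), chlorine transfer and E1cB loss of HCl give the cycloheptenone with the alkene at C5=C1, and acid unmasks the methyl ketone while C10 is untouched.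

**Step 4**
Reactants: 9 (4R)-4-methyl-3-(3-oxobutyl)cyclohept-2-en-1-one
Product: 10 (3S,4R)-4-methyl-3-(3-oxobutyl)cycloheptan-1-one
Conditions: H2 (1 atm), 10 % Pd/C, EtOAc, rt
Reagents that add atoms: none
Why: Heterogeneous hydrogenation; A(1,2) strain with the side chain on C1 makes the C10 methyl pseudo-axial, so H2 adds to C1 from the opposite face and gives the cis side-chain/methyl relation (C1–H trans to C10–Me), and C1 is now β to the ketone and cannot epimerise.

**Step 5**
Reactants: 10 (3S,4R)-4-methyl-3-(3-oxobutyl)cycloheptan-1-one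
Product: 11 (8R,8aR)-3,8-dimethyl-2,5,6,7,8,8a-hexahydroazulen-4(1H)-one
Conditions: KOH, MeOH, 50 °C
Reagents that add atoms: none
Why: Intramolecular aldol condensation of a 1,6-diketone; the C5 enolate of the ring ketone closes the five-membered ring onto the methyl ketone and dehydration to the tetrasubstituted enone is the thermodynamic sink (the other aldol modes are bridged, reversible and cannot dehydrate), with C1 and C10 not enolisable.

**Step 6**
Reactants: 11 (8R,8aR)-3,8-dimethyl-2,5,6,7,8,8a-hexahydroazulen-4(1H)-one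
Product: 12 N′-[(8R,8aR)-3,8-dimethyl-2,5,6,7,8,8a-hexahydroazulen-4(1H)-ylidene]-4-methylbenzenesulfonohydrazide
Conditions: TsNHNH2, EtOH, AcOH (cat.), 60 °C
Reagents that add atoms: 4-methylbenzenesulfonohydrazide, Cc1ccc(cc1)S(=O)(=O)NN
Why: Tosylhydrazone formation (condensation) at the only carbonyl group; no stereocentre is affected.

**Step 7**
Reactants: 12 tosylhydrazone from step 6
Product: 14 (8R,8aR)-3,8-dimethyl-1,2,6,7,8,8a-hexahydroazulene, via vinyllithium 13 (not isolated)
Conditions: LDA (3 equiv), THF, −78 °C → rt; then H2O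
Reagents that add atoms: none
Why: Shapiro reaction; α′-deprotonation at C7 and loss of sulfinate and N2 give the C6 vinyllithium, whose protonation leaves the conjugated C4=C5–C6=C7 diene with no oxygen on the skeleton.

**Step 8**
Reactants: 14 (8R,8aR)-3,8-dimethyl-1,2,6,7,8,8a-hexahydroazulene
Product: 15 (−)-α-gurjunene, (1aR,4R,4aR,7bS)-1,1,4,7-tetramethyl-1a,2,3,4,4a,5,6,7b-octahydro-1H-cyclopropa[e]azulene
Conditions: (iPr-PDI)CoBr2 (10 mol %), Me2CCl2, Zn, ZnBr2, THF, rt
Reagents that add atoms: 2,2-dichloropropane, CC(C)(Cl)Cl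
Why: Cobalt-catalysed reductive dimethylcyclopropanation of a 1,3-diene (Simmons–Smith-type CMe2 transfer); the carbenoid takes the cis-disubstituted C6=C7 alkene rather than the tetrasubstituted one and should approach from the β-face because C10 and C9 hang below the diene plane (C1–H is β), which sets C6 and C7.

**Step 9**
Reactants: 16 benzene-1,3-diol (resorcinol)
Product: 19 benzene-1,3,5-triol (phloroglucinol), via bis-TMS ether 17 (not isolated), via aryl boronate 18 (not isolated)
Conditions: HMDS, TMSCl (cat.), 80 °C, concentrate; [Ir(OMe)(cod)]2 (1.5 mol %), dtbpy, B2pin2, THF, 80 °C; then Oxone, acetone–H2O, rt; dil. HCl work-up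
Reagents that add atoms: potassium peroxymonosulfate (Oxone), OOS(=O)(=O)[O-].[K+]
Why: One-pot silylation, sterically controlled Ir-catalysed C–H borylation at C5 (the only C–H without an ortho substituent) and oxidation of the C–B bond; the aqueous work-up also removes the TMS groups.

**Step 10**
Reactants: 19 benzene-1,3,5-triol
Product: 20 2,4,6-trihydroxybenzene-1,3-dicarbaldehyde
Conditions: POCl3, DMF, dioxane, 0 °C → rt; then H2O, 60 °C
Reagents that add atoms: N,N-dimethylformamide, CN(C)C=O; water, O
Why: Vilsmeier–Haack formylation; the electron-rich ring is formylated twice and the third position is deactivated by the two formyl groups.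

**Step 11**
Reactants: 15 (−)-α-gurjunene; 20 2,4,6-trihydroxybenzene-1,3-dicarbaldehyde; 21 3-methylbutanal
Product: 23 (−)-macrocarpal D, via o-quinone methide 22 (not isolated)
Conditions: TRIP (10 mol %; enantiomer exposing the Si face of C9′), 20 (1.2 equiv), 21 (2 equiv), CHCl3–H2O (5 equiv H2O), 40 °C
Reagents that add atoms: water, O
Why: Proposed new method: the phosphoric acid promotes Knoevenagel-type condensation of 20 with 21 to the o-quinone methide 22 and holds it by two hydrogen bonds (P=O···H–O and P–O–H···O=C) so that one face is shielded; the tetrasubstituted C4=C5 alkene of 15, made electron-rich by the adjacent cyclopropane, attacks the Si face of C9′ through its β-face (the α-face is blocked by C10 and its methyl group), forming the C4–C9′ bond and setting 4R and 9′R; the bisected cyclopropylcarbinyl cation at C5 opens by C6–C11 cleavage to the C5=C6 alkene and the tertiary C11 cation, which water captures as the carbinol, with C1, C7 and C10 untouched; the closest known reactions are chiral-phosphoric-acid-catalysed additions and [4+2] cycloadditions of alkenes to in situ o-quinone methides, the uncatalysed three-component o-quinone-methide/terpene coupling and the acid-induced cyclopropylcarbinyl-to-homoallyl opening.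

## Compound list

1 | 2-iodocyclohex-2-en-1-one | O=C1CCCC=C1I | starting material
2 | 2-ethenyl-2-methyl-1,3-dioxolane | C=CC1(C)OCCO1 | starting material
3 | 9-[2-(2-methyl-1,3-dioxolan-2-yl)ethyl]-9-borabicyclo[3.3.1]nonane (not isolated) | CC1(CCB2C3CCCC2CCC3)OCCO1 | intermediate
4 | 2-[2-(2-methyl-1,3-dioxolan-2-yl)ethyl]cyclohex-2-en-1-one | CC1(CCC2=CCCCC2=O)OCCO1 | intermediate
5 | trimethyl{[(3R)-3-methyl-2-[2-(2-methyl-1,3-dioxolan-2-yl)ethyl]cyclohex-1-en-1-yl]oxy}silane (not isolated) | C[C@@H]1CCCC(O[Si](C)(C)C)=C1CCC1(C)OCCO1 | intermediate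
6 | trimethyl{[(5R)-5-methyl-6-[2-(2-methyl-1,3-dioxolan-2-yl)ethyl]bicyclo[4.1.0]heptan-1-yl]oxy}silane (cis-fused, C1/C6 face unassigned) | C[C@@H]1CCCC2(O[Si](C)(C)C)CC12CCC1(C)OCCO1 | intermediate
7 | (4R)-3-chloro-4-methyl-3-[2-(2-methyl-1,3-dioxolan-2-yl)ethyl]cycloheptan-1-one (not isolated) | C[C@@H]1CCCC(=O)CC1(Cl)CCC1(C)OCCO1 | intermediate
8 | (4R)-4-methyl-3-[2-(2-methyl-1,3-dioxolan-2-yl)ethyl]cyclohept-2-en-1-one (not isolated) | C[C@@H]1CCCC(=O)C=C1CCC1(C)OCCO1 | intermediate
9 | (4R)-4-methyl-3-(3-oxobutyl)cyclohept-2-en-1-one | C[C@@H]1CCCC(=O)C=C1CCC(C)=O | intermediate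
10 | (3S,4R)-4-methyl-3-(3-oxobutyl)cycloheptan-1-one | CC(=O)CC[C@H]1CC(=O)CCC[C@H]1C | intermediate
11 | (8R,8aR)-3,8-dimethyl-2,5,6,7,8,8a-hexahydroazulen-4(1H)-one | O=C1CCC[C@@H](C)[C@H]2CCC(C)=C12 | intermediate
12 | tosylhydrazone of 11 | Cc1ccc(cc1)S(=O)(=O)NN=C1CCC[C@@H](C)[C@H]2CCC(C)=C12 | intermediate
13 | [(8R,8aR)-3,8-dimethyl-1,2,6,7,8,8a-hexahydroazulen-4-yl]lithium (not isolated) | [Li]C1=CCC[C@@H](C)[C@H]2CCC(C)=C12 | intermediate
14 | (8R,8aR)-3,8-dimethyl-1,2,6,7,8,8a-hexahydroazulene | CC1=C2C=CCC[C@@H](C)[C@H]2CC1 | intermediate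
15 | (−)-α-gurjunene, (1aR,4R,4aR,7bS)-1,1,4,7-tetramethyl-1a,2,3,4,4a,5,6,7b-octahydro-1H-cyclopropa[e]azulene | C[C@@H]1CC[C@@H]2[C@@H](C2(C)C)C3=C(CC[C@H]13)C | intermediate
16 | benzene-1,3-diol (resorcinol) | Oc1cccc(O)c1 | starting material
17 | 1,3-bis(trimethylsilyloxy)benzene (not isolated) | C[Si](C)(C)Oc1cccc(O[Si](C)(C)C)c1 | intermediate
18 | 2-[3,5-bis(trimethylsilyloxy)phenyl]-4,4,5,5-tetramethyl-1,3,2-dioxaborolane (not isolated) | C[Si](C)(C)Oc1cc(O[Si](C)(C)C)cc(c1)B1OC(C)(C)C(C)(C)O1 | intermediate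
19 | benzene-1,3,5-triol (phloroglucinol) | Oc1cc(O)cc(O)c1 | intermediate
20 | 2,4,6-trihydroxybenzene-1,3-dicarbaldehyde | O=Cc1c(O)cc(O)c(C=O)c1O | intermediate
21 | 3-methylbutanal | CC(C)CC=O | starting material
22 | 2,4-diformyl-3,5-dihydroxy-6-(3-methylbutylidene)cyclohexa-2,4-dien-1-one (o-quinone methide, not isolated) | CC(C)CC=C1C(=O)C(C=O)=C(O)C(C=O)=C1O | intermediate
23 | (−)-macrocarpal D (1R,4R,7R,10R,9′R) | CC(C)C[C@@H](c1c(O)c(C=O)c(O)c(C=O)c1O)[C@@]1(C)CC[C@H]2C1=C[C@H](C(C)(C)O)CC[C@H]2C | target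

## Step count and risk

Total steps: 11. Longest linear sequence: 9 (steps 1–8, then 11).

Steps most likely to fail, each with a fallback:

Step 11 (the proposed new step). The catalyst may not control the C9′ configuration, the acid may isomerise 15, or the reaction may stop at the chroman. The fallback uses known chemistry and sets out from 15 together with 20 and 21. Uncatalysed three-component coupling (NaOAc, AcOH, 80 °C) gives the hetero-Diels–Alder adducts, from which the chroman carrying O on C5 and C9′ on C4 on the β-face with 9′R configuration F7 is separated from its 9′-epimer by chromatography. Brief treatment of F7 with TsOH·H2O in wet acetone ionises the tertiary C5–O bond, and the same cyclopropylcarbinyl-to-homoallyl opening and hydration return the route at 23.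

Step 2. The α-substituted enone may react slowly or with low ee, and Me3Al/TMSOTf may open the dioxolane. The fallback sets out from 4. CBS reduction gives (S)-2-[2-(2-methyl-1,3-dioxolan-2-yl)ethyl]cyclohex-2-en-1-ol F1. Hydroxyl-directed Simmons–Smith cyclopropanation (Et2Zn, CH2I2) gives (1R,2S,6S)-1-[2-(2-methyl-1,3-dioxolan-2-yl)ethyl]bicyclo[4.1.0]heptan-2-ol F2. Dess–Martin oxidation gives (1R,6S)-1-[2-(2-methyl-1,3-dioxolan-2-yl)ethyl]bicyclo[4.1.0]heptan-2-one F3. Li/NH3 reduction then cleaves the exocyclic cyclopropane bond that overlaps with the carbonyl group, turning the cyclopropane CH2 into the C10 methyl group, and the regiodefined enolate is trapped with TMSCl. The route is rejoined at 5, which is cyclopropanated to 6 as in step 2.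

Step 8. The cobalt carbenoid may be unreactive towards this cyclic diene or add from the wrong face. The fallback sets out from 14. Rh2(esp)2-catalysed cyclopropanation with dimethyl diazomalonate at the less hindered C6=C7 alkene gives the 11,11-bis(methoxycarbonyl) analogue of α-gurjunene F4. LiAlH4 reduction gives the 11,11-bis(hydroxymethyl) compound F5, and MsCl/Et3N gives the bis(methanesulfonate) F6. LiEt3BH reduction of both primary sulfonates returns the route at 15.

## Further compounds

F1 | step 2 | (S)-2-[2-(2-methyl-1,3-dioxolan-2-yl)ethyl]cyclohex-2-en-1-ol | O[C@H]1CCCC=C1CCC1(C)OCCO1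
F2 | step 2 | (1R,2S,6S)-1-[2-(2-methyl-1,3-dioxolan-2-yl)ethyl]bicyclo[4.1.0]heptan-2-ol | O[C@H]1CCC[C@H]2C[C@@]12CCC1(C)OCCO1
F3 | step 2 | (1R,6S)-1-[2-(2-methyl-1,3-dioxolan-2-yl)ethyl]bicyclo[4.1.0]heptan-2-one | O=C1CCC[C@H]2C[C@@]12CCC1(C)OCCO1
F4 | step 8 | 11,11-bis(methoxycarbonyl) analogue of α-gurjunene (dimethyl cyclopropane-1,1-dicarboxylate, ring stereochemistry as in 15) | C[C@@H]1CC[C@@H]2[C@@H](C2(C(=O)OC)C(=O)OC)C3=C(CC[C@H]13)C
F5 | step 8 | 11,11-bis(hydroxymethyl) analogue of α-gurjunene | C[C@@H]1CC[C@@H]2[C@@H](C2(CO)CO)C3=C(CC[C@H]13)C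
F6 | step 8 | 11,11-bis(methanesulfonyloxymethyl) analogue of α-gurjunene | C[C@@H]1CC[C@@H]2[C@@H](C2(COS(C)(=O)=O)COS(C)(=O)=O)C3=C(CC[C@H]13)C
F7 | step 11 | hetero-Diels–Alder chroman of 22 and 15 (O on C5, C9′ on C4, both β; 9′R) | CC(C)C[C@H]1c2c(O)c(C=O)c(O)c(C=O)c2O[C@]23[C@@H]4C(C)(C)[C@@H]4CC[C@@H](C)[C@H]2CC[C@]13C
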